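**Plan**

- Retrosynthesis: the bond between C1 of the 3,4,5-trimethoxyphenyl ring and C2 of the benzofuran is cut first, then the furan C3–C3a bond (Heck transform), then the O–allyl bond and the C–I bond, which leads back to vanillin.
- Enabling feature: C2, C3 and the C3-methyl of the furan ring are a disguised allyl group on the phenol oxygen, and the benzo ring (OMe at C7 next to the ring oxygen, CHO at C5 para to it) is the vanillin ring. After ring closure C2–H is the only C–H of the furan ring, α to oxygen, with C3 blocked by the methyl group.
- Forward: vanillin is iodinated ortho to OH and O-allylated. One palladium-catalysed operation then closes the furan ring (5-exo Heck, double-bond shift into the ring) and joins the trimethoxyphenyl ring at C2 by C–H arylation.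
- Stereochemistry: the target has no stereocentre and no hindered axis, so the wording "single enantiomer" is taken to be without consequence; the one achiral compound is made and nothing has to be set.

Key step: step 3

**Step 1**
Reactants: 1 vanillin (4-hydroxy-3-methoxybenzaldehyde)
Product: 2 iodovanillin (4-hydroxy-3-iodo-5-methoxybenzaldehyde)
Conditions: I2, KI, NaHCO3, H2O, rt
Reagents that add atoms: iodine, II
Why: Electrophilic aromatic iodination of the phenoxide, in which the hydroxyl group directs iodine to its only free ortho position because the para position carries the formyl group.

**Step 2**
Reactants: 2 iodovanillin (4-hydroxy-3-iodo-5-methoxybenzaldehyde)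
Product: 3 allyl ether (4-(allyloxy)-3-iodo-5-methoxybenzaldehyde)
Conditions: allyl bromide, K2CO3, DMF, 50 °C
Reagents that add atoms: allyl bromide, C=CCBr
Why: Williamson ether synthesis, in which the acidic phenol is deprotonated by carbonate and the phenoxide displaces bromide in an SN2 reaction while the aldehyde and the aryl iodide stay untouched.

**Step 3**
Reactants: 3 allyl ether (4-(allyloxy)-3-iodo-5-methoxybenzaldehyde); 4 aryl bromide (5-bromo-1,2,3-trimethoxybenzene)
Product: 7 ocophyllal B (7-methoxy-3-methyl-2-(3,4,5-trimethoxyphenyl)benzofuran-5-carbaldehyde), via exocyclic alkene 5 (not isolated), via 3-methylbenzofuran 6 (not isolated)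
Conditions: Pd(OAc)2 (5 mol %), PCy3·HBF4 (10 mol %), PivOH (30 mol %), K2CO3 (3 equiv), DMA, argon, 80 °C, then 120 °C, one pot
Reagents that add atoms: none
Why: Proposed new method: one palladium catalyst is asked to run two known cycles in sequence in one flask (auto-tandem catalysis), the closest known reaction types being the intramolecular Mizoroki–Heck cyclization of o-iodophenyl allyl ethers to 3-methylbenzofurans and the pivalate-assisted C2–H arylation of benzofurans with aryl bromides by concerted metalation–deprotonation. Pd(0) should insert into the C–I bond of 3, the aryl–palladium species should add across the allyl double bond in a 5-exo-trig carbopalladation that closes the furan ring (new C3–C3a bond), β-hydride elimination should give the exocyclic alkene 5, and palladium hydride re-addition and elimination should move the double bond into the ring to give the aromatic 3-methylbenzofuran 6. At the higher temperature the catalyst should insert into the C–Br bond of 4, the aryl–palladium pivalate should cleave the C2–H bond of 6 by concerted metalation–deprotonation, and reductive elimination should form the aryl–C2 bond of 7. No stereocentre is created, since the transient sp3 carbon C3 of the alkylpalladium intermediate is flattened again by β-hydride elimination and isomerization. The order of events rests on oxidative addition into C–I being far faster than into the C–Br bond of the electronically neutral bromide 4 and on the ring closure being intramolecular, which the temperature staging reinforces. The site of arylation is secured by the substrate, because C2–H is the only C–H bond of the furan ring, is acidified by the adjacent oxygen, and C3 is blocked by the methyl group.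

**Compound list**

1 | vanillin (4-hydroxy-3-methoxybenzaldehyde) | COc1cc(C=O)ccc1O | starting material
2 | iodovanillin (4-hydroxy-3-iodo-5-methoxybenzaldehyde) | COc1cc(C=O)cc(I)c1O | intermediate
3 | 4-(allyloxy)-3-iodo-5-methoxybenzaldehyde | C=CCOc1c(I)cc(C=O)cc1OC | intermediate
4 | 5-bromo-1,2,3-trimethoxybenzene | COc1cc(Br)cc(OC)c1OC | starting material
5 | 7-methoxy-3-methylene-2,3-dihydrobenzofuran-5-carbaldehyde | C=C1COc2c(OC)cc(C=O)cc21 | intermediate
6 | 7-methoxy-3-methylbenzofuran-5-carbaldehyde | Cc1coc2c(OC)cc(C=O)cc12 | intermediate
7 | ocophyllal B (7-methoxy-3-methyl-2-(3,4,5-trimethoxyphenyl)benzofuran-5-carbaldehyde) | COc1cc(-c2oc3c(OC)cc(C=O)cc3c2C)cc(OC)c1OC | target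

**Step count and risks**

Total step count: 3. Longest linear sequence: 3 steps (vanillin 1 to 7; bromide 4 is bought and enters in step 3).

Steps most likely to fail:

1. Step 3 (proposed new method). Three processes may spoil it:
   - Pd(0) may ionize the allyl aryl ether and so strip the allyl group, since the formyl-substituted phenoxide is a good leaving group; this competes with insertion into the C–I bond.
   - The aryl bromide may undergo intermolecular Heck arylation of the allyl or exocyclic double bond before aromatization.
   - The iodide released in the first stage may slow the C–H cleavage stage.

   Fallback, known chemistry throughout: setting out from 3, the intramolecular Mizoroki–Heck cyclization is run alone under ligand-free conditions (Pd(OAc)2, n-Bu4NCl, Na2CO3, DMF, 80 °C) and 7-methoxy-3-methylbenzofuran-5-carbaldehyde 6 is isolated free of halide salts. Electrophilic bromination at C2 (NBS, DMF, 0 °C to rt, dark) should then give 2-bromo-7-methoxy-3-methylbenzofuran-5-carbaldehyde F1. Suzuki–Miyaura coupling of F1 with commercial 3,4,5-trimethoxyphenylboronic acid (COc1cc(B(O)O)cc(OC)c1OC; Pd(PPh3)4, K2CO3, dioxane/H2O, 90 °C) comes back to the route at 7.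

2. Step 1. The iodination may stall or run on to over-iodination and oxidation of the aldehyde by hypoiodite, which would leave material that is hard to separate from vanillin.

   Fallback that avoids the halogen altogether: setting out from 1, O-alkylation with chloroacetone (K2CO3, cat. KI, acetone, reflux) should give 3-methoxy-4-(2-oxopropoxy)benzaldehyde F2. Acid-mediated cyclodehydration of this α-aryloxy ketone (P2O5 in methanesulfonic acid, 50 °C) is an intramolecular Friedel–Crafts-type attack of the ketone on the only free position ortho to the ether oxygen followed by loss of water, and should give the 3-methylbenzofuran. The fallback comes back to the route at 6, which is then isolated and arylated at C2 with 4 under the second-stage conditions of step 3.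

3. Step 2. O-alkylation may be sluggish because the phenoxide is flanked by iodine and methoxy and is made weakly nucleophilic by the para formyl group; forcing conditions would invite side reactions of the aldehyde.

   Fallback: setting out from 2, Mitsunobu etherification with allyl alcohol (PPh3, DIAD, THF, 0 °C to rt) activates the alcohol and not the phenoxide and uses the high acidity of the phenol; it comes back to the route at 3. This fallback makes no compound outside the compound list (F0).

**Further compounds**

F1 | step 3 | 2-bromo-7-methoxy-3-methylbenzofuran-5-carbaldehyde | Cc1c(Br)oc2c(OC)cc(C=O)cc12
F2 | step 1 | 3-methoxy-4-(2-oxopropoxy)benzaldehyde | CC(=O)COc1ccc(C=O)cc1OC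
F0 | step 2 | none | none
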